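## Structural features

The target (14) is a symmetric dimer. Two identical, fully substituted benzene rings (ring A) are each fused to a 2,2-dimethyl-3,4-dihydro-2H-pyran (ring B) to give a chroman. The two chromans are joined through their C6 carbons by one sp3 methine that also carries a 5-methylhexyl chain, so the bridge is a 6-methylheptane-1,1-diyl unit. Each ring A is an acylphloroglucinol: C8 bears the isobutyryl group, its two ortho oxygens are the pyran O1 (on C8a) and the C7 hydroxyl, and the oxygen para to it is the C5 hydroxyl. C4a carries the pyran CH2CH2 unit and C6 the bridge. The molecule has no stereocentre, because the bridging carbon bears two identical aryl groups, so no configuration has to be set and no stereocentres stand next to each other. The fragile parts are the doubly benzylic methine flanked by four ortho hydroxyls (open to acid- or heat-induced retro-Friedel–Crafts cleavage through an ortho-quinone methide), the electron-rich phenols, and the hindered, enolisable aryl isopropyl ketones. The real difficulty is regiochemical: the pyran oxygen must be an oxygen ortho to the acyl group and not the para oxygen, although both flank C4a, and the bridge must go to the one remaining ring carbon. The key step exploits C2 of each ring B, a quaternary carbon holding two methyl groups and O1. At the ester oxidation level the unit O1–C2–C3–C4–C4a–C8a is a 3,4-dihydrocoumarin, so the four C2–CH3 bonds can come from a methyl Grignard reagent, and the lactone oxygen identifies the future pyran oxygen.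

## Logic of the disconnections

14 ⇒ 13. The bonds concerned are the two C5 O–CH2Ar ether bonds, present in 13 and absent in 14. The C5 oxygen has to stay capped until ring B is closed, because it is the second oxygen next to C4a. Nothing is gained in skeleton, but all four free phenols next to the bridge are postponed to the last step. The forward step must cleave two benzylic C–O bonds without touching the ketones or the diarylmethine.

13 ⇒ 12. The O1–C2 bond of each ring B is cut. A tertiary alkyl aryl ether next to a phenol is the product of capture of a tertiary cation, so both pyrans open to acyclic tertiary carbinols. The forward step demands that only one phenol oxygen can reach the cation (secured by the C5 ether in 12) and that the acid is mild enough for the bridge.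

12 ⇒ 9 + 10. The four C2–CH3 bonds are cut. Each carbinol carbon becomes the carbonyl carbon of a six-membered aryl lactone whose ring oxygen is the phenol that 12 has free next to the chain. Four C–C bonds and two quaternary carbons go back to two ester carbonyls, and the ring locks the chain to the right oxygen. The forward step needs the lactone to react before the isobutyryl ketone, with at least six equivalents of 10 consumed.

9 ⇒ 6 (twice) + 7. The two aryl C6–CH bonds at the bridge are cut. The bridge carbon is an aldehyde carbon, the two halves are identical, and in 6 the C6 position is the only unsubstituted ring carbon, so no oligomer can form. The molecule is halved. The forward step requires two electrophilic substitutions on a ring of moderate nucleophilicity without opening the lactone or losing the ether.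

6 ⇒ 3 + 4. The C4a–C4 bond and the O1–C2 acyl–oxygen bond are cut. C2–C3–C4 is a three-carbon acid; because the para oxygen of 3 is etherified, the only oxygen beside the new C–C bond is one ortho to the ketone. The lactone ring is removed and a symmetric arene with two equivalent free carbons results. The forward step needs an ether that survives Brønsted acid and an annulation that stops after one ring.

3 ⇒ 1 + 2. The para O–CH2Ar bond is cut. This oxygen is the only one not hydrogen-bonded to the ketone and is the most acidic, so it can be addressed alone. The cut reaches purchasable materials. The forward step requires mono-O-alkylation without C-alkylation.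

## Other disconnections considered

Alternative 1: The cut is the C4a–C4 bond of each pyran, leading from the bis(2,2-dimethyl-2H-chromene) di-O-benzyl ether A1 back to the bis(aryl 1,1-dimethylpropargyl ether) A2. In A2 the ether oxygen is the one ortho to the acyl group and has one free ortho carbon. Heating A2 should trigger two aromatic propargyl Claisen rearrangements, each followed by a 1,5-hydrogen shift and an oxa-6π electrocyclisation, to give A1. Hydrogenation of A1 would saturate both C3=C4 bonds and remove the benzyl ethers in one operation, giving 14.

- In its favour: the pyran oxygen is fixed by O-alkylation before any C–C bond is made, the [3,3] shift has only one free ortho carbon to go to, no acid and no organometallic reagent are needed, and both rings close in the same step.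
- Against it here: in the bridged substrate the propargylation must choose the acyl-ortho hydroxyl next to the free carbon over the other acyl-ortho hydroxyl next to the bridge. Both are chelated, so only sterics differentiate them. Tertiary propargyl ethers of chelated phenols are slow to form, and the rearrangement needs prolonged heating of a substrate whose diarylmethine is flanked by free phenols.
- Comparison: on structure the chosen plan is the stronger, since the capped para oxygen leaves only one oxygen able to lactonise. On mechanism the alternative is the equal of the chosen plan and is milder in reagents. On step economy it is equal or one step shorter, because ring closure needs no separate step and the final hydrogenation does two jobs.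

Alternative 2: The cut is, in each arene, the ring bond between the acyl-bearing carbon and its hydroxyl-bearing neighbour, leading from the bridged bis(isobutyrylphloroglucinol) A3 back to the bridged bis(4-hydroxy-6-(3-methyl-2-oxobutyl)pyran-2-one) A4. Mg(OMe)2 in methanol should open both pyrones to triketo esters and steer them into the Claisen mode of cyclisation, building both benzene rings with the acyl groups and the bridge in place.

- In its favour: no protecting group, a biomimetic and two-directional construction, and a magnesium-templated cyclisation of a known type.
- Against it here: A3 is what 1 and 7 would give by direct condensation, so the step builds what can be bought. A4 needs its own multi-step synthesis. The aldol mode of cyclisation competes. A3 still lacks both pyran rings and has a free carbon flanked by an ortho and a para oxygen, so the regiochemical problem is untouched.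
- Comparison: on structure it addresses the arene, which is not the difficulty, and leaves the pyran oxygen undecided. On mechanism it is the better of the two in avoiding protecting groups. On step economy it is clearly worse, because a regiocontrolled chroman annulation, probably with the same protection as in the chosen plan, would still have to follow.

Alternative 3: The cut is the C8a–O1 bond of each pyran, leading from the tetra-O-benzyl ether A5 of the target back to the bis(fluoroarene) A6, which carries a 3-hydroxy-3-methylbutyl chain on C4a and fluorine on C8a. KOtBu in DMF should deprotonate both tertiary alcohols, and each alkoxide should displace the fluoride ortho to the ketone by intramolecular addition–elimination, closing both pyrans.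

- In its favour: the fluorine marks the ring carbon absolutely, so the para-oxygen isomer cannot form. Ring closure is basic, so the bridge and the benzyl ethers see no acid, and on that point it is better than the chosen plan. A5 is one hydrogenolysis away from 14.
- Against it here: the only activating group is one ketone that is twisted out of the ring plane by its two ortho neighbours. The nucleophile is a hindered, basic tertiary alkoxide next to enolisable ketones. A6 needs a fluorinated acylresorcinol core that has to be built from the start, four benzyl ethers (two on hindered chelated phenols), and a bridging reaction on a less nucleophilic fluoroarene.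
- Comparison: on structure the idea is the same as in the chosen plan, a marker on C8a, but the lactone oxygen arrives together with the three-carbon unit whereas the fluorine must be carried from the beginning. On mechanism the two are equal in regiochemical certainty. On step economy the alternative is much longer.

Key step: step 4

Remarks on the chemistry (assumptions and design choices):
- Compounds 1 and 7 are taken as purchasable; positions are quoted in chroman numbering (O1, C2, C3, C4, C4a, C5 to C8, C8a).
- All structures were checked atom by atom against the target: pyran oxygen ortho to the acyl group, C5 hydroxyl para to it, bridge on C6. No connectivity needed correcting.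
- The key-step substrate 9 carries one ether per ring, on the C5 oxygen only. The chelated C7 hydroxyl is meta to the C4a chain and cannot compete in the pyran closure. Leaving it free saves a double alkylation of a hindered phenol under base in the presence of the base-labile aryl lactones, at the cost of two more equivalents of 10.
- The C5 ether is a 4-(trifluoromethyl)benzyl ether. It must survive three Brønsted-acid steps (2, 3 and 5); the electron-poor benzyl group resists acid ionisation and O-to-C migration far better than benzyl, is inert to 10, and is still cleaved by hydrogenolysis.

## Route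

Step 1
Reactants: 1 isobutyrylphloroglucinol (2-methyl-1-(2,4,6-trihydroxyphenyl)propan-1-one); 2 4-(trifluoromethyl)benzyl bromide
Product: 3 1-[2,6-dihydroxy-4-{[4-(trifluoromethyl)phenyl]methoxy}phenyl]-2-methylpropan-1-one
Conditions: 2 (1.0 equiv, slow addition), K2CO3 (1.05 equiv), DMF, 0 °C → rt
Reagents that add atoms: 4-(trifluoromethyl)benzyl bromide (2), BrCc1ccc(cc1)C(F)(F)F
Why: Williamson ether synthesis; the para hydroxyl is the only one not chelated to the ketone and is the most acidic, so one equivalent of weak base should give its phenoxide selectively, and the polar aprotic solvent favours O- over C-alkylation.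

Step 2
Reactants: 3 1-[2,6-dihydroxy-4-{[4-(trifluoromethyl)phenyl]methoxy}phenyl]-2-methylpropan-1-one; 4 acrylic acid
Product: 6 7-hydroxy-8-(2-methylpropanoyl)-5-{[4-(trifluoromethyl)phenyl]methoxy}-3,4-dihydro-2H-chromen-2-one, via hydroxy acid 5 (not isolated)
Conditions: 4 (1.3 equiv), Amberlyst-15 (sulfonic acid resin), BHT (cat.), toluene, 100 °C
Reagents that add atoms: acrylic acid (4), C=CC(=O)O
Why: Acid-catalysed Friedel–Crafts conjugate addition (hydroarylation) at one of the two equivalent free ring carbons gives 5, which should lactonise onto the only free neighbouring hydroxyl, an oxygen ortho to the ketone, since the other neighbour is the ether. The aryl ester lowers the nucleophilicity of the ring and so should discourage a second annulation, and the electron-poor benzyl ether should resist acid cleavage.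

Step 3
Reactants: 6 7-hydroxy-8-(2-methylpropanoyl)-5-{[4-(trifluoromethyl)phenyl]methoxy}-3,4-dihydro-2H-chromen-2-one (2.1 equiv); 7 6-methylheptanal
Product: 9 1,1-bis[7-hydroxy-8-(2-methylpropanoyl)-2-oxo-5-{[4-(trifluoromethyl)phenyl]methoxy}-3,4-dihydro-2H-chromen-6-yl]-6-methylheptane, via benzylic carbinol 8 (not isolated)
Conditions: 7 (1.0 equiv, slow addition), TsOH·H2O (20 mol%), ClCH2CH2Cl, 60 °C
Reagents that add atoms: 6-methylheptanal (7), CC(C)CCCCC=O
Why: Acid-catalysed alkylidene-bisphenol condensation: hydroxyalkylation at C6 (ortho to the free hydroxyl and to the ether oxygen) gives 8, which should ionise to an ortho-quinone methide or benzylic cation and alkylate a second molecule of 6. Only one ring carbon per arene is free, so no oligomer can form, the lactone is stable to anhydrous acid, and the new methine bears two identical aryl groups and is not a stereocentre.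

Step 4
Reactants: 9 1,1-bis[7-hydroxy-8-(2-methylpropanoyl)-2-oxo-5-{[4-(trifluoromethyl)phenyl]methoxy}-3,4-dihydro-2H-chromen-6-yl]-6-methylheptane; 10 methylmagnesium bromide
Product: 12 1,1-bis[4,6-dihydroxy-3-(3-hydroxy-3-methylbutyl)-5-(2-methylpropanoyl)-2-{[4-(trifluoromethyl)phenyl]methoxy}phenyl]-6-methylheptane, via bis(methyl ketone) 11 (not isolated)
Conditions: 10 (12 equiv, 3 M in Et2O), THF, −40 → 0 °C; then H2O
Reagents that add atoms: methylmagnesium bromide (10), C[Mg]Br
Why: Double Grignard addition to an ester, here the long-known conversion of 3,4-dihydrocoumarins into 2-(3-hydroxy-3-methylbutyl)phenols, run in both halves at once. The first two equivalents of 10 deprotonate the chelated C7 hydroxyls; methyl then adds to each aryl-ester carbonyl, the tetrahedral intermediate expels the C8a aryloxide to leave methyl ketone 11 as its magnesium salt, and a second addition to this unhindered ketone gives the tertiary alkoxide, so that four C2–CH3 bonds are formed. No ring is closed and no stereocentre is created, so neither a mode of closure nor a controlling element has to be named. The selectivity needed is lactone before isobutyryl ketone: the aryl ester is a strongly activated acyl donor, whereas the ketone carries a branched alkyl group, is flanked by two ortho oxygens and is conjugated from the outset with the C7 aryloxide and, after ring opening, with a second one, which makes it a vinylogous carboxylate that can at most enolise reversibly. Low temperature and the absence of more oxophilic additives should keep it that way. The aryloxide set free is the oxygen ortho to the acyl group, and the carbinol chain on C4a lies between it and the etherified C5 oxygen, which is what the next step relies on.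

Step 5
Reactants: 12 1,1-bis[4,6-dihydroxy-3-(3-hydroxy-3-methylbutyl)-5-(2-methylpropanoyl)-2-{[4-(trifluoromethyl)phenyl]methoxy}phenyl]-6-methylheptane
Product: 13 1,1-bis[7-hydroxy-2,2-dimethyl-8-(2-methylpropanoyl)-5-{[4-(trifluoromethyl)phenyl]methoxy}-3,4-dihydro-2H-chromen-6-yl]-6-methylheptane
Conditions: TsOH·H2O (10 mol%), toluene, 50 °C
Reagents that add atoms: none
Why: Acid-catalysed cyclodehydration: the tertiary carbinol ionises (any alkene formed by elimination re-protonates to the same cation) and is captured by the adjacent C8a hydroxyl to close the six-membered ring. The C5 oxygen is etherified, the C7 hydroxyl is out of reach and no ring carbon is free, so only the desired pyran should form, and catalytic acid at moderate temperature should spare the bridge and the ethers.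

Step 6
Reactants: 13 1,1-bis[7-hydroxy-2,2-dimethyl-8-(2-methylpropanoyl)-5-{[4-(trifluoromethyl)phenyl]methoxy}-3,4-dihydro-2H-chromen-6-yl]-6-methylheptane
Product: 14 1,1-bis[5,7-dihydroxy-2,2-dimethyl-8-(2-methylpropanoyl)-3,4-dihydro-2H-chromen-6-yl]-6-methylheptane (CNP0275635.0, achiral)
Conditions: H2 (1–3 atm), Pd(OH)2/C, EtOAc–MeOH, rt
Reagents that add atoms: none
Why: Catalytic hydrogenolysis of the two benzylic C–O bonds of aryl arylmethyl ethers. The chelated, hindered aryl ketones, the diarylmethine and the non-benzylic pyran C–O bonds should not react under these conditions.

## Compound list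

1 | isobutyrylphloroglucinol (2-methyl-1-(2,4,6-trihydroxyphenyl)propan-1-one) | CC(C)C(=O)c1c(O)cc(O)cc1O | starting material
2 | 4-(trifluoromethyl)benzyl bromide | BrCc1ccc(cc1)C(F)(F)F | starting material
3 | 1-[2,6-dihydroxy-4-{[4-(trifluoromethyl)phenyl]methoxy}phenyl]-2-methylpropan-1-one | CC(C)C(=O)c1c(O)cc(OCc2ccc(cc2)C(F)(F)F)cc1O | intermediate
4 | acrylic acid | C=CC(=O)O | starting material
5 | 3-[2,4-dihydroxy-3-(2-methylpropanoyl)-6-{[4-(trifluoromethyl)phenyl]methoxy}phenyl]propanoic acid | OC(=O)CCc1c(O)c(C(=O)C(C)C)c(O)cc1OCc1ccc(cc1)C(F)(F)F | intermediate
6 | 7-hydroxy-8-(2-methylpropanoyl)-5-{[4-(trifluoromethyl)phenyl]methoxy}-3,4-dihydro-2H-chromen-2-one | CC(C)C(=O)c1c(O)cc(OCc2ccc(cc2)C(F)(F)F)c2CCC(=O)Oc12 | intermediate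
7 | 6-methylheptanal | CC(C)CCCCC=O | starting material
8 | 7-hydroxy-6-(1-hydroxy-6-methylheptyl)-8-(2-methylpropanoyl)-5-{[4-(trifluoromethyl)phenyl]methoxy}-3,4-dihydro-2H-chromen-2-one (racemic) | CC(C)CCCCC(O)c1c(O)c(C(=O)C(C)C)c2OC(=O)CCc2c1OCc1ccc(cc1)C(F)(F)F | intermediate
9 | 1,1-bis[7-hydroxy-8-(2-methylpropanoyl)-2-oxo-5-{[4-(trifluoromethyl)phenyl]methoxy}-3,4-dihydro-2H-chromen-6-yl]-6-methylheptane | CC(C)CCCCC(c1c(OCc2ccc(cc2)C(F)(F)F)c2c(c(C(=O)C(C)C)c1O)OC(=O)CC2)c1c(OCc2ccc(cc2)C(F)(F)F)c2c(c(C(=O)C(C)C)c1O)OC(=O)CC2 | intermediate
10 | methylmagnesium bromide | C[Mg]Br | starting material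
11 | 1,1-bis[4,6-dihydroxy-5-(2-methylpropanoyl)-3-(3-oxobutyl)-2-{[4-(trifluoromethyl)phenyl]methoxy}phenyl]-6-methylheptane | CC(C)CCCCC(c1c(OCc2ccc(cc2)C(F)(F)F)c(CCC(C)=O)c(O)c(C(=O)C(C)C)c1O)c1c(OCc2ccc(cc2)C(F)(F)F)c(CCC(C)=O)c(O)c(C(=O)C(C)C)c1O | intermediate
12 | 1,1-bis[4,6-dihydroxy-3-(3-hydroxy-3-methylbutyl)-5-(2-methylpropanoyl)-2-{[4-(trifluoromethyl)phenyl]methoxy}phenyl]-6-methylheptane | CC(C)CCCCC(c1c(OCc2ccc(cc2)C(F)(F)F)c(CCC(C)(C)O)c(O)c(C(=O)C(C)C)c1O)c1c(OCc2ccc(cc2)C(F)(F)F)c(CCC(C)(C)O)c(O)c(C(=O)C(C)C)c1O | intermediate
13 | 1,1-bis[7-hydroxy-2,2-dimethyl-8-(2-methylpropanoyl)-5-{[4-(trifluoromethyl)phenyl]methoxy}-3,4-dihydro-2H-chromen-6-yl]-6-methylheptane | CC(C)CCCCC(c1c(OCc2ccc(cc2)C(F)(F)F)c2c(c(C(=O)C(C)C)c1O)OC(C)(C)CC2)c1c(OCc2ccc(cc2)C(F)(F)F)c2c(c(C(=O)C(C)C)c1O)OC(C)(C)CC2 | intermediate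
14 | 1,1-bis[5,7-dihydroxy-2,2-dimethyl-8-(2-methylpropanoyl)-3,4-dihydro-2H-chromen-6-yl]-6-methylheptane (achiral) | CC(C)CCCCC(c1c(O)c2c(c(C(=O)C(C)C)c1O)OC(C)(C)CC2)c1c(O)c2c(c(C(=O)C(C)C)c1O)OC(C)(C)CC2 | target

## Step count and least certain steps

Total step count: 6. Longest linear sequence: 6 steps (1 → 3 → 6 → 9 → 12 → 13 → 14).

Step 4 (key step). The most likely failures are loss of chemoselectivity once the reagent is in large excess (methyl addition to the isobutyryl ketone), arrest after the first addition (a cyclic magnesium hemiketalate that does not collapse, or enolisation of the methyl ketone), and precipitation of polyanionic magnesium salts so that one half reacts incompletely. The fallback separates the two additions. It sets out from 9, whose lactones would be opened with Me(MeO)NH·HCl and iPrMgCl in THF to the bis(N-methoxy-N-methylamide) F1. MeMgBr would then stop at the chelated tetrahedral stage and give the bis(methyl ketone) 11 as an isolated compound on work-up. A second treatment of 11 with MeMgBr at −78 °C, where only the unhindered methyl ketones should react, comes back to the route at 12.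

Step 3. The most likely failure is slow electrophilic substitution on a ring deactivated by the acyl and acyloxy groups, so that acid-catalysed self-condensation of the enolisable aldehyde, or arrest at the carbinol or styrene stage, competes; crowding in the second arylation adds to this. The fallback uses the far more nucleophilic phenolate. It sets out from 6, which would be saponified with LiOH in aqueous THF to the salt of hydroxy acid 5. In the same alkaline aqueous ethanol, 5 would be condensed with 7 (0.5 equiv) at rt by the phenolate hydroxyalkylation and ortho-quinone methide addition sequence typical of acylphloroglucinols. Acidification would give the bridged bis(hydroxy acid) F2. Re-lactonisation with TsOH·H2O (cat.) in toluene with a Dean–Stark trap can only use the oxygen next to the chain, since the other neighbour is etherified, and comes back to the route at 9.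

Step 2. The most likely failures are acid-promoted loss or migration of the arylmethyl group despite its deactivation, a second annulation at the other free carbon, and polymerisation of acrylic acid on a slowly reacting arene. The fallback avoids strong acid. It sets out from 3, which would be heated with triethyl orthoacrylate and pivalic acid (cat.) in toluene at reflux to the cyclic ortho ester 2,2-diethoxy-7-hydroxy-8-(2-methylpropanoyl)-5-{[4-(trifluoromethyl)phenyl]methoxy}-3,4-dihydro-2H-chromene F3. Hydrolysis with dilute HCl in aqueous THF at rt comes back to the route at 6.

Step 6. The most likely failure is sluggish hydrogenolysis of the electron-poor benzylic C–O bonds, giving incomplete deprotection, with reduction of an aryl ketone if conditions are forced. The fallback is a nucleophilic dealkylation. It sets out from 13, which would be treated with NaSEt in DMF at 80–100 °C. SN2 attack at the benzylic carbon should expel the aryloxide para to the acyl group and, after acidification, comes back to the route at 14. This fallback makes no new compound (F0).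

Step 1. The most likely failures are over-alkylation at a chelated hydroxyl and C-alkylation of the phloroglucinol nucleus. The fallback avoids the free phenoxide. It sets out from 1, which would be etherified under Mitsunobu conditions with 4-(trifluoromethyl)benzyl alcohol, PPh3 and DIAD in THF at 0 °C → rt; only the most acidic, non-chelated para hydroxyl should be engaged, and the sequence comes back to the route at 3. This fallback makes no new compound (F0).

## Further compounds

F1 | step 4 | 1,1-bis[4,6-dihydroxy-3-{3-[methoxy(methyl)amino]-3-oxopropyl}-5-(2-methylpropanoyl)-2-{[4-(trifluoromethyl)phenyl]methoxy}phenyl]-6-methylheptane | CC(C)CCCCC(c1c(OCc2ccc(cc2)C(F)(F)F)c(CCC(=O)N(C)OC)c(O)c(C(=O)C(C)C)c1O)c1c(OCc2ccc(cc2)C(F)(F)F)c(CCC(=O)N(C)OC)c(O)c(C(=O)C(C)C)c1O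
F2 | step 3 | 1,1-bis[3-(2-carboxyethyl)-4,6-dihydroxy-5-(2-methylpropanoyl)-2-{[4-(trifluoromethyl)phenyl]methoxy}phenyl]-6-methylheptane | CC(C)CCCCC(c1c(OCc2ccc(cc2)C(F)(F)F)c(CCC(O)=O)c(O)c(C(=O)C(C)C)c1O)c1c(OCc2ccc(cc2)C(F)(F)F)c(CCC(O)=O)c(O)c(C(=O)C(C)C)c1O
F3 | step 2 | 2,2-diethoxy-7-hydroxy-8-(2-methylpropanoyl)-5-{[4-(trifluoromethyl)phenyl]methoxy}-3,4-dihydro-2H-chromene | CCOC1(OCC)CCc2c(O1)c(C(=O)C(C)C)c(O)cc2OCc1ccc(cc1)C(F)(F)F
F0 | step 6 | none | none
F0 | step 1 | none | none
A1 | alternative 1 | bridged bis(2,2-dimethyl-2H-chromene) di-O-benzyl ether | CC(C)CCCCC(c1c(OCc2ccccc2)c2c(c(C(=O)C(C)C)c1O)OC(C)(C)C=C2)c1c(OCc2ccccc2)c2c(c(C(=O)C(C)C)c1O)OC(C)(C)C=C2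
A2 | alternative 1 | bridged bis(aryl 1,1-dimethylpropargyl ether) di-O-benzyl ether | CC(C)CCCCC(c1c(OCc2ccccc2)cc(OC(C)(C)C#C)c(C(=O)C(C)C)c1O)c1c(OCc2ccccc2)cc(OC(C)(C)C#C)c(C(=O)C(C)C)c1O
A3 | alternative 2 | bridged bis(isobutyrylphloroglucinol) with one free ring carbon per arene | CC(C)CCCCC(c1c(O)cc(O)c(C(=O)C(C)C)c1O)c1c(O)cc(O)c(C(=O)C(C)C)c1O
A4 | alternative 2 | 3,3'-(6-methylheptane-1,1-diyl)bis[4-hydroxy-6-(3-methyl-2-oxobutyl)-2H-pyran-2-one] | CC(C)CCCCC(C1=C(O)C=C(CC(=O)C(C)C)OC1=O)C1=C(O)C=C(CC(=O)C(C)C)OC1=O
A5 | alternative 3 | tetra-O-benzyl ether of the target bis-chroman | CC(C)CCCCC(c1c(OCc2ccccc2)c2c(c(C(=O)C(C)C)c1OCc1ccccc1)OC(C)(C)CC2)c1c(OCc2ccccc2)c2c(c(C(=O)C(C)C)c1OCc1ccccc1)OC(C)(C)CC2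
A6 | alternative 3 | bridged bis(fluoroarene) with 3-hydroxy-3-methylbutyl chains, tetra-O-benzyl ether | CC(C)CCCCC(c1c(OCc2ccccc2)c(CCC(C)(C)O)c(F)c(C(=O)C(C)C)c1OCc1ccccc1)c1c(OCc2ccccc2)c(CCC(C)(C)O)c(F)c(C(=O)C(C)C)c1OCc1ccccc1
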